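I decided to follow the capture agent by hand before letting any integrator speak, since its charge bounds the trapped intermediate at 5.00%.

substrate 0.020 M; reagent 2.00 equiv (fed, over 12 min); capture agent 1.00 mM; free catalyst 1 mol%; second catalyst 0.99 mol%; time 30 h; the fed solution adds 0.50 times the starting volume

    substrate + free catalyst → free catalyst + open intermediate (k1 = 34 /M/s)
    reagent + second catalyst + open intermediate → second catalyst + target (k2 = 400 /M²/s)
    substrate + target → side product (k3 = 0.083 /M/s)
    open intermediate + capture agent → trapped intermediate (k4 = 0.046 /M/s)

- percentages count the substrate that a species holds: one side product counts as two
- every charge counts on the volume at the start, and the solution that is fed holds the whole dose
- the reaction counts as stopped when no species that holds the substrate changes by six tenths of a point or more over the second half of the time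
- run time (flask): 30 h

- the state of affairs at 30 h: stopped, and by what, or still going (it is still moving / all of the substrate has reacted / the reagent has run out first / no working catalyst is left)
- part of the substrate gone at 30 h
- the target standing at 30 h, as a percentage of the substrate charged
- the trapped intermediate standing at 30 h, as a percentage of the substrate charged

At the bench one says that a slow trap takes, of what passes through an intermediate, the ratio of its rate to the main rate. I turned both rates into times, with every amount on the final volume. With 1.50 equiv of reagent, a middle value between the full dose and what stands once one equivalent is used, the open intermediate has a pseudo-first-order lifetime τ on the reagent step of 15.8 min. Capture at the charged capture agent then takes a share of 2.90%.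

But that rule holds the capture agent constant, and the charge allows a trapped intermediate of 5.00%. The border is the ratio of the two shares, which I call the capture number N: the lifetime τ divided by the clock t_c, the mean time a capture agent molecule survives among open intermediate standing at the full substrate level. That clock is 27.2 min, so N is 0.581, and the rule's share stays below the cap without being small against it. My estimate, with open intermediate held at that level for one lifetime τ, puts the capture agent at exp(−N) of its charge, or 55.9%, and my trapped intermediate at the cap times (1 − exp(−N)), or 2.20%.

The forecast said: all of the substrate has reacted, with conversion 100%, target 95% and trapped intermediate 2.6%, in a range from 1.8% to 3.5%. Its ground for the capture was that “the slow capture uses about half of the capture agent during the intermediate's short life”. My figure lies lower than its 2.6%, though inside that range.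

The flask gave: all of the substrate has reacted, with conversion 100%, target 95.4% and trapped intermediate 2.56%. Its capture agent stood at 49% of charge at 30.0 h, which reads back as N of 0.713, higher than my 0.581, and half of its capture turnover was done by 0.177 h, earlier than the 0.249 h of the reagent step.

The neighbour charged with 0.800 equiv of reagent holds less reagent than the one equivalent its substrate needs, so in my reckoning τ has no finite value there once that dose is used. Counting the cap as taken, I expected about 15.0% of its substrate to stay open, and N there becomes the run time over a clock lengthened by that share: 9.94, which gives a trapped intermediate of 5.00%. Computed at 30.0 h, that neighbour holds trapped intermediate 5.00%, open intermediate 14.5%, target 79.5%, reagent 0% of its charge, and capture agent 0% of its charge.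

All constants are invented; the result is computed.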